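All constants come from no measurement; what happens was integrated by code.

The constants 0.16 L mol⁻¹ min⁻¹ and 0.034 L mol⁻¹ min⁻¹ belong to the first and second exchange on a starting complex, each of which spends one incoming ligand and frees one leaving ligand. Their ratio is the selectivity factor 4.71: at equal concentrations the first exchange runs faster than the second.

the same everywhere: incoming ligand 0.960 M; time 8.0 h
- summer: starting complex 0.20 M
- dawn: starting complex 0.40 M
- midnight: starting complex 0.80 M
- noon: starting complex 1.5 M

- in percentages every species weighs as the starting complex in it: one idle adduct counts as two
- for complex with two exchanged the idle adduct is counted in
- in an amount of complex with two exchanged, one idle adduct counts as one complex with two exchanged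
- the concentration of complex with two exchanged that is asked is that of its free form alone
- "hardly changes" means that all values lie within two and a half points (for a concentration: within two and a half percent of the largest)
- run time (summer): 8.0 h

1. [complex with two exchanged] (only what is free in solution) at the end for summer, dawn, midnight, noon, in this order
2. the course of these numbers from the first flask to the last (hardly changes / rises all the way / rises, then falls / falls all the way / falls, then rises)

Write C for the complex with one exchanged and D for the complex with two exchanged, idle adduct counted in. C holds one spent incoming ligand and D holds two. The ligand budget, B = 0.480 M, is the concentration of D that the ligand charge can pay for. At a ligand concentration of zero, [D] = B − [C]/2.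

In summer the starting complex charge 0.20 M stays below B. The half-lives 0.075 h and 0.35 h, reckoned at the concentrations as charged, are far shorter than 8.0 h, so the estimate is [D] = 0.20 M, with 0.560 M of ligand to spare.

At dawn the spare ligand is s = 0.160 M. Freezing the ligand at s gives C a half-life of 2.12 h and leaves 0.0294 M of C. That is the weak link, since the ligand really stands at s + [C]. With the starting complex reckoned as C from the start, the ratio [C]/(s + [C]) decays at the constant rate k₂s, with k₂ the second constant. Starting from 0.714, it reaches 0.0525. So the estimate for dawn is 0.00886 M of C and [D] = 0.391 M.

At midnight and noon the starting complex charge exceeds B, so the ligand is the limiting reagent. At noon the ligand charge is below the starting complex charge 1.5 M, and by the budget [D] tends to zero as [C] nears 0.960 M. The hand reckoning stops there, without a number for midnight or noon, and expects a row that rises, then falls.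

The forecast gave 0.2 M, 0.391 M, 0.216 M and 0.05 M, course rises, then falls, noting for summer that “ligand stays in excess”.

    starting complex + incoming ligand → leaving ligand + complex with one exchanged (k1 = 0.16 L mol⁻¹ min⁻¹)
    complex with one exchanged + incoming ligand → leaving ligand + complex with two exchanged (k2 = 0.034 L mol⁻¹ min⁻¹)
    starting complex + complex with two exchanged ⇌ idle adduct, settled at all times (K3 = 1.4 L mol⁻¹)

The flasks give 0.200 M, 0.391 M, 0.216 M and 0.0487 M of free complex with two exchanged, and the course rises, then falls. The row turns at a starting complex of 0.48 M, which is B. At noon, 0 % of the incoming ligand stands at 8.00 h, and complex with one exchanged stands at 52.2 % of the starting complex charged. The budget then gives 0.0885 M of complex with two exchanged, idle adduct counted in. The noon flask holds 5.92 % of its charge in that form, which is 0.0888 M.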